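The ratio of added ligand charged to added ligand spare, once the racemization catalyst is bound, gives you a measure, for this catalyst and ligand, of the racemization a recipe buys.

| setting | spring | dawn | dusk | flask |
|---|---|---|---|---|
| left-handed substrate | 15 mM | 15 mM | 15 mM | 15 mM |
| right-handed substrate | 15 mM | 15 mM | 15 mM | 15 mM |
| gas | 5.7 mM (held) | 5.7 mM (held) | 5.7 mM (held) | 5.7 mM (held) |
| racemization catalyst | 0.5 mol% | 2 mol% | 1 mol% | 1 mol% |
| added ligand | 0.35 mM | 0.35 mM | 0.17 mM | 0.35 mM |
| remark | run made earlier | run made earlier | run made earlier |  |
| time |  |  |  | 25 min |

| run | time / min | left-handed product / % | right-handed product / % |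
|---|---|---|---|
| spring | 1.50 | 2.8 | 0 |
| spring | 2.50 | 9.1 | 0 |
| spring | 4.00 | 14.3 | 0 |
| spring | 8.00 | 30.5 | 0 |
| spring | 12.0 | 39.2 | 0.2 |
| spring | 20.0 | 53.0 | 0 |
| dawn | 1.50 | 4.3 | 0 |
| dawn | 2.50 | 7.0 | 0 |
| dawn | 4.00 | 14.3 | 0.9 |
| dawn | 8.00 | 33.0 | 0 |
| dawn | 12.0 | 46.4 | 1.0 |
| dawn | 20.0 | 65.4 | 0.7 |
| dusk | 1.50 | 4.9 | 0 |
| dusk | 3.00 | 7.7 | 0 |
| dusk | 6.00 | 23.3 | 0.8 |
| dusk | 10.0 | 38.6 | 1.3 |
| dusk | 20.0 | 65.3 | 1.1 |

(standard deviation of a reading: 1 percentage point)

- coupling partner is single-handed; left-handed substrate and right-handed substrate are mirror images of each other, charged as a racemate, each of them at the stated concentration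
- at the start none of the gas is in solution
- an excess is the difference of the two amounts in percent of their sum
- an excess is below zero if the other one leads
- the handed part of coupling partner does not stay in what it makes, so the products of the two hands are mirror images too

* excess of left-handed product over right-handed product in the product at 2.5 min
* excess of left-handed product over right-handed product in the product at 25 min
* part of the left-handed substrate and right-handed substrate charged together that has reacted at 25 min

Left-handed product beyond the left-handed substrate charged has come through racemization, so the decision is whether this ligand charge leaves the catalyst enough working time. Suppose added ligand captures racemization catalyst one to one in a second-order step. Free catalyst summed over time until capture is then the natural logarithm of that ratio divided by the capture rate constant. Reading the loading on left-handed substrate, the flask holds 0.150 mM of catalyst, and the logarithm, which I call the capture index, is 0.560.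

The same reckoning gives 0.241 for spring. Dawn and dusk, with different charges, give 1.95 and 2.14. At 20.0 min those two read 65.4% and 65.3% left-handed product, against 53.0% for spring. The flask's index is higher than spring's and lower than dawn's. Interpolating on the logarithm of the index, I expect 58.0% left-handed product in the flask at that time. I would charge the flask unchanged, expecting a curve between spring's and dawn's.

The forecast gives 98%, 96.8% and 67% for the three questions, reasoning that “The flask also has ligand in excess (0.30 vs 0.35 mM), so it should be throttled too”. Its catalyst figure differs from my 0.150 mM, but it also expects a throttled flask.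

The simulated flask gives excesses of 98.6% at 2.5 min and 96.8% at 25 min, with 64.1% reacted, on this scheme:

    gas ⇌ coupling partner, rate k1*(csat - [coupling partner]) (kL = 0.00820 s⁻¹)
    coupling partner + left-handed substrate → left-handed product (k = 0.720 M⁻¹ s⁻¹)
    coupling partner + right-handed substrate → right-handed product (k = 0.00470 M⁻¹ s⁻¹)
    left-handed substrate + racemization catalyst ⇌ right-handed substrate + racemization catalyst, rate k4*[racemization catalyst]*[left-handed substrate] forward; the back reaction follows from the equilibrium constant (k = 28.0 M⁻¹ s⁻¹)
    racemization catalyst + added ligand ⇌ idle complex (K = 1.70 × 10⁵ M⁻¹, k = 12.0 M⁻¹ s⁻¹)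
    coupling partner → decomposition product (k = 7.40 × 10⁻⁶ s⁻¹)

In this flask, ligand binding relaxes with a half-life of 4.42 min at 25.0 min, much shorter than the 68 min half-life of left-handed substrate by forward racemization alone, while idle complex holds 96.0% of the catalyst charged. Counting capture as one-way, the capture index times the ratio of racemization to capture rate constants makes about 1.31 forward racemization lifetimes in this flask. The neighbour flask with 0.88 mM of added ligand has index 0.187, which makes about 0.436, and it reaches 53.8% reacted at 25 min.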